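**Plan**

1. Cuts: the silyl ether last, then the ring bond C5–C10 of the cyclohexane (C5–C6–C7–C8–C9–C10). This bond is the central σ-bond of the 1,5-diene C2=C1–C10–C5–C4=C3 (vinyl on quaternary C10 next to the 2-propenyl unit on C5), so the ring can arise by joining the inner ends of two allyl units held on a preformed butyrolactone.
2. Further cuts: C8–O ester, C2–B/C14–H (diene), C8–C9 (isoprenyl unit plus C8 aldehyde), C11–C13 (enolate methylation), C6–C7 and the lactone C–O (succinate aldol–lactonisation), C4=C5 (olefination of a dioxanone).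
3. Forward: the lactone is built first and is the only skeleton ring before the key step. The two arms follow: an alkylidene cyclic carbonate on C6 (masks C15–OH, arms C3) and an (E)-allyl boronate grown from C8. Pd-mediated closure of the carbocycle is the last ring closure; desilylation ends the route.
4. Stereochemistry: C6 and C7 from the (S)-benzyl oxazolidinone; C11 and C8 relayed from C7; C5 and quaternary C10 set together in the ring closure (chair transition state locked by the trans lactone bonds, E-allyl geometry); the side-chain centre is bought as the (R)-hydroxy ester.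

Key step: step 15

Remark: locants C1–C15 are those of the elemanolide skeleton of the target (ring C5–C10; vinyl C1=C2 and methyl C14 on C10; C3=C4–C15 on C5; lactone O–C6, C7, C11–C13, C12=O; ester on C8–O); 2-(bromomethyl)buta-1,3-diene (16) is assumed to be purchasable (otherwise a known two-step derivative of isoprene).

**Route**

Step 1
Reactants: 1 2,2-dimethyl-1,3-dioxan-5-one; 2 diethyl (cyanomethyl)phosphonate
Product: 3 2-(2,2-dimethyl-1,3-dioxan-5-ylidene)acetonitrile
Conditions: NaH, THF, 0 °C → rt
Reagents that add atoms: none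
Why: Horner–Wadsworth–Emmons olefination of an electron-poor, unhindered ketone; the product has no E/Z isomers because C4 carries two identical CH2O arms, a symmetry used again in steps 14 and 15.

Step 2
Reactants: 3 2-(2,2-dimethyl-1,3-dioxan-5-ylidene)acetonitrile
Product: 5 2-(2,2-dimethyl-1,3-dioxan-5-ylidene)acetaldehyde, via N-aluminio aldimine 4 (not isolated)
Conditions: DIBAL-H (1.1 equiv), CH2Cl2, −78 °C; aq. potassium sodium tartrate, rt
Reagents that add atoms: water, O
Why: single hydride addition to the conjugated nitrile and hydrolysis of the aluminated aldimine on neutral work-up (nitrile-to-aldehyde reduction) should give the enal without touching the acetonide.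

Step 3
Reactants: 6 (4S)-4-benzyl-1,3-oxazolidin-2-one; 7 methyl 4-chloro-4-oxobutanoate
Product: 8 (4S)-4-benzyl-3-(4-methoxy-4-oxobutanoyl)-1,3-oxazolidin-2-one
Conditions: n-BuLi, THF, −78 °C; then 7, −78 → 0 °C
Reagents that add atoms: none
Why: N-acylation of the lithiated oxazolidinone by the acid chloride, the standard entry to an Evans imide.

Step 4
Reactants: 8 (4S)-4-benzyl-3-(4-methoxy-4-oxobutanoyl)-1,3-oxazolidin-2-one; 5 2-(2,2-dimethyl-1,3-dioxan-5-ylidene)acetaldehyde
Product: 10 (4S)-4-benzyl-3-{[(2R,3S)-2-[(2,2-dimethyl-1,3-dioxan-5-ylidene)methyl]-5-oxooxolan-3-yl]carbonyl}-1,3-oxazolidin-2-one, via syn-aldol hydroxy ester 9 (not isolated)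
Conditions: Bu2BOTf, i-Pr2NEt, CH2Cl2, −78 → 0 °C; 5, −78 → 0 °C; pH 7 buffer, MeOH, H2O2; crude, PPTS (cat.), toluene, 50 °C
Reagents that add atoms: none
Why: Evans syn-aldol reaction of the (Z)-boron enolate (enolisation at the imide α-CH2, not at the ester) through a Zimmerman–Traxler chair should set C7 and C6 under auxiliary control, and the γ-hydroxy ester then closes to the trans-4,5-disubstituted butyrolactone (aldol–lactonisation as used for paraconic acids).

Step 5
Reactants: 10 lactone imide
Product: 12 (2R,3S)-2-[(2,2-dimethyl-1,3-dioxan-5-ylidene)methyl]-5-oxooxolane-3-carboxylic acid, via peroxy acid 11 (not isolated)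
Conditions: LiOH, H2O2, THF/H2O, 0 °C; Na2SO3; 1 M HCl to pH 3, 0 °C
Reagents that add atoms: hydrogen peroxide (as LiOOH), OO
Why: hydroperoxide attacks the exocyclic imide carbonyl (standard auxiliary cleavage), sulfite reduces the peracid, and any ring-opened hydroxy acid can only reclose to the same γ-lactone on acidification.

Step 6
Reactants: 12 lactone acid
Product: 13 (2R,3S,4S)-2-[(2,2-dimethyl-1,3-dioxan-5-ylidene)methyl]-4-methyl-5-oxooxolane-3-carboxylic acid
Conditions: NaHMDS (2.2 equiv), THF, −78 °C; MeI, −78 → −40 °C; 1 M HCl work-up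
Reagents that add atoms: iodomethane, CI
Why: alkylation of the carboxylate/lactone-enolate dianion should occur anti to the C7 substituent (trans α-alkylation of β-substituted butyrolactone enolates, precedented on paraconic acids) and so set C11, while the carboxylate protects C7–H from deprotonation and ring opening.

Step 7
Reactants: 13 methylated lactone acid
Product: 15 (2R,3S,4S)-2-[(2,2-dimethyl-1,3-dioxan-5-ylidene)methyl]-4-methyl-5-oxooxolane-3-carbaldehyde, via acid chloride 14 (not isolated)
Conditions: 1-chloro-N,N,2-trimethylprop-1-en-1-amine, CH2Cl2, 0 °C; then LiAlH(Ot-Bu)3, THF, −78 °C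
Reagents that add atoms: none
Why: neutral acid chloride formation followed by reduction with the hindered alkoxyaluminium hydride at low temperature should stop at the aldehyde and leave the lactone and acetonide intact; the trans arrangement at C7 is also the thermodynamic one.

Step 8
Reactants: 15 lactone aldehyde; 16 2-(bromomethyl)buta-1,3-diene
Product: 17 (3S,4R,5R)-5-[(2,2-dimethyl-1,3-dioxan-5-ylidene)methyl]-4-[(1S)-1-hydroxy-3-methylidenepent-4-en-1-yl]-3-methyloxolan-2-one
Conditions: Zn dust, THF/sat. aq. NH4Cl, 0 °C → rt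
Reagents that add atoms: none
Why: zinc-mediated Barbier isoprenylation in a near-neutral aqueous medium (so the new γ-hydroxy lactone should not translactonise), with Felkin–Anh addition anti to the larger, oxygen-bearing C7–C6 branch expected to favour the required C8 configuration.

Step 9
Reactants: 18 methyl (2R)-3-hydroxy-2-methylpropanoate
Product: 19 methyl (2R)-3-[(tert-butyldiphenylsilyl)oxy]-2-methylpropanoate
Conditions: TBDPSCl, imidazole, CH2Cl2, rt
Reagents that add atoms: tert-butyl(chloro)diphenylsilane, CC(C)(C)[Si](Cl)(c1ccccc1)c1ccccc1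
Why: imidazole-promoted silylation of the primary alcohol with a group that survives the later mild acid step.

Step 10
Reactants: 19 silyl ether ester
Product: 20 (2R)-3-[(tert-butyldiphenylsilyl)oxy]-2-methylpropanoic acid
Conditions: LiOH, THF/MeOH/H2O, 0 °C; 1 M HCl
Reagents that add atoms: lithium hydroxide, [Li+].[OH-]
Why: cold saponification of the methyl ester, a standard operation on this class of α-methyl β-silyloxy esters that should not epimerise the α-centre.

Step 11
Reactants: 17 homoallylic alcohol; 20 silyloxy acid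
Product: 21 ester of 17 (at C8–O) with 20, all stereocentres as in 17 and 20
Conditions: DCC, DMAP (cat.), CH2Cl2, 0 °C → rt
Reagents that add atoms: none
Why: Steglich esterification acylates C8–OH with retention under conditions mild enough to limit epimerisation of the acid α-centre.

Step 12
Reactants: 21 diene ester
Product: 22 (E)-allyl pinacol boronate: 21 after addition of H to C14 and B(pin) to C2, C1=C10 double bond E (C9 trans to C2)
Conditions: HBpin (1.3 equiv), FeCl2·(2-iminopyridine) (5 mol %), Mg (10 mol %), Et2O, rt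
Reagents that add atoms: pinacolborane, [H]B1OC(C)(C)C(C)(C)O1
Why: iron-catalysed 1,4-hydroboration of a 2-substituted 1,3-diene through the s-cis diene complex should deliver the linear allyl boronate with H at C14 and boron at C2 and thereby fix the (E) geometry of C1=C10, while the isolated trisubstituted alkene, esters and lactone are inert to HBpin.

Step 13
Reactants: 22 allyl boronate acetonide
Product: 23 diol: 22 with the acetonide removed (2-ylidenepropane-1,3-diol on C5)
Conditions: PPTS (cat.), MeOH, rt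
Reagents that add atoms: none
Why: acid-catalysed transacetalisation to methanol removes the six-membered acetonide under conditions that should spare the TBDPS ether, the esters and the pinacol allyl boronate.

Step 14
Reactants: 23 diol
Product: 25 cyclic carbonate of 23 (5-ylidene-1,3-dioxan-2-one on C5; (E)-allyl boronate on C9), via mono-imidazolide 24 (not isolated)
Conditions: CDI (1.3 equiv), DMAP (cat.), CH2Cl2 (dilute), 0 °C → rt
Reagents that add atoms: 1,1'-carbonyldiimidazole, O=C(n1ccnc1)n1ccnc1
Why: carbonylation of the 1,3-diol through the mono-imidazolide closes the six-membered cyclic carbonate, which at once masks C15–OH and activates the C3–O bond for ionisation.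

Step 15
Reactants: 25 cyclic carbonate allyl boronate
Product: 27 (3S,3aR,4S,6S,7R,7aR)-6-ethenyl-7-(3-hydroxyprop-1-en-2-yl)-3,6-dimethyl-2-oxooctahydro-1-benzofuran-4-yl (2R)-3-[(tert-butyldiphenylsilyl)oxy]-2-methylpropanoate, via O-boryl ether 26 (not isolated)
Conditions: Pd2(dba)3 (2.5 mol %), 1,2-bis(diphenylphosphino)benzene (6 mol %), THF (5 mM), 45 °C; aq. NH4Cl
Reagents that add atoms: none
Why: Proposed new method: Pd(0) should ionise one of the two equivalent allylic C–O bonds of the alkylidene cyclic carbonate with loss of CO2, giving a π-allyl complex over C3–C4–C5 whose C15 alkoxide activates the pinacol boronate; the (E)-allyl group moves to palladium, and the small-bite-angle diphosphine enforces a bis(η1-allyl)palladium that undergoes 3,3′-reductive elimination through a chair-like seven-membered transition state, joining C5 to C10 and releasing the C1=C2 vinyl, the C3=C4 methylene and the C15–O–B(pin) ether 26, which is hydrolysed on work-up. The closest known reaction types are the intermolecular branch-selective Pd-catalysed coupling of allyl boronates with allylic carbonates or chlorides, which creates quaternary carbons by the same 3,3′-reductive elimination, and the Pd-catalysed closure of tethered allyl stannane/allyl carboxylate pairs to 1,2-dialkenylcycloalkanes; a closure at a fully substituted carbon from a boronate and a decarboxylating cyclic carbonate has not been shown. The cyclohexane C5–C6–C7–C8–C9–C10 is closed by the C5–C10 bond in a mode that is exo with respect to both allyl units (6-exo at C5 and at C10, both new C=C bonds outside the ring). C5 and C10 are set together: the trans-disposed lactone bonds C6–O and C7–C11 must be diequatorial in the forming chair and C8–O follows, so the palladacycle can only be fused through equatorial C5–C4 and C10–C1 bonds (trans-decalin-like chair–chair), which places H5 and the C14 methyl axial; at C10 this also rests on the (E) geometry of the boronate (C9 pseudo-equatorial) and at C5 on the syn π-allyl. The step needs 3,3′- over 1,1′- or 1,3′-coupling (bite angle of the ligand; six- against ten- or eight-membered ring), ionisation of the strained primary carbonate in preference to the allylic lactone C6–O bond, and high dilution against intermolecular coupling.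

Step 16
Reactants: 27 silyl-protected elemanolide
Product: 28 (3S,3aR,4S,6S,7R,7aR)-6-ethenyl-7-(3-hydroxyprop-1-en-2-yl)-3,6-dimethyl-2-oxooctahydro-1-benzofuran-4-yl (2R)-3-hydroxy-2-methylpropanoate (target)
Conditions: HF·pyridine, pyridine/THF, 0 °C → rt
Reagents that add atoms: none
Why: buffered fluoride cleavage of the primary silyl ether, under which the lactone, the ester and both 1,1-disubstituted and monosubstituted alkenes should be stable.

**Compound list**

1 | 2,2-dimethyl-1,3-dioxan-5-one | CC1(C)OCC(=O)CO1 | starting material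
2 | diethyl (cyanomethyl)phosphonate | CCOP(=O)(CC#N)OCC | starting material
3 | 2-(2,2-dimethyl-1,3-dioxan-5-ylidene)acetonitrile | N#CC=C1COC(C)(C)OC1 | intermediate
4 | N-(diisobutylalumanyl)-2-(2,2-dimethyl-1,3-dioxan-5-ylidene)ethan-1-imine | CC(C)C[Al](CC(C)C)N=CC=C1COC(C)(C)OC1 | intermediate (not isolated)
5 | 2-(2,2-dimethyl-1,3-dioxan-5-ylidene)acetaldehyde | O=CC=C1COC(C)(C)OC1 | intermediate
6 | (4S)-4-benzyl-1,3-oxazolidin-2-one | O=C1OC[C@H](Cc2ccccc2)N1 | starting material
7 | methyl 4-chloro-4-oxobutanoate | COC(=O)CCC(Cl)=O | starting material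
8 | (4S)-4-benzyl-3-(4-methoxy-4-oxobutanoyl)-1,3-oxazolidin-2-one | COC(=O)CCC(=O)N1[C@@H](Cc2ccccc2)COC1=O | intermediate
9 | methyl (3S,4R)-3-{[(4S)-4-benzyl-2-oxo-1,3-oxazolidin-3-yl]carbonyl}-5-(2,2-dimethyl-1,3-dioxan-5-ylidene)-4-hydroxypentanoate | O=C(N1[C@@H](Cc2ccccc2)COC1=O)[C@@H](CC(=O)OC)[C@H](O)C=C3COC(C)(C)OC3 | intermediate (not isolated)
10 | (4S)-4-benzyl-3-{[(2R,3S)-2-[(2,2-dimethyl-1,3-dioxan-5-ylidene)methyl]-5-oxooxolan-3-yl]carbonyl}-1,3-oxazolidin-2-one (trans lactone) | O=C(N1[C@@H](Cc2ccccc2)COC1=O)[C@@H]3[C@H](OC(=O)C3)C=C4COC(C)(C)OC4 | intermediate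
11 | (2R,3S)-2-[(2,2-dimethyl-1,3-dioxan-5-ylidene)methyl]-5-oxooxolane-3-carboperoxoic acid | OOC(=O)[C@@H]1[C@H](OC(=O)C1)C=C2COC(C)(C)OC2 | intermediate (not isolated)
12 | (2R,3S)-2-[(2,2-dimethyl-1,3-dioxan-5-ylidene)methyl]-5-oxooxolane-3-carboxylic acid | OC(=O)[C@@H]1[C@H](OC(=O)C1)C=C2COC(C)(C)OC2 | intermediate
13 | (2R,3S,4S)-2-[(2,2-dimethyl-1,3-dioxan-5-ylidene)methyl]-4-methyl-5-oxooxolane-3-carboxylic acid (all-trans) | OC(=O)[C@@H]1[C@H](OC(=O)[C@H]1C)C=C2COC(C)(C)OC2 | intermediate
14 | (2R,3S,4S)-2-[(2,2-dimethyl-1,3-dioxan-5-ylidene)methyl]-4-methyl-5-oxooxolane-3-carbonyl chloride | ClC(=O)[C@@H]1[C@H](OC(=O)[C@H]1C)C=C2COC(C)(C)OC2 | intermediate (not isolated)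
15 | (2R,3S,4S)-2-[(2,2-dimethyl-1,3-dioxan-5-ylidene)methyl]-4-methyl-5-oxooxolane-3-carbaldehyde | O=C[C@@H]1[C@H](OC(=O)[C@H]1C)C=C2COC(C)(C)OC2 | intermediate
16 | 2-(bromomethyl)buta-1,3-diene | C=CC(=C)CBr | starting material
17 | (3S,4R,5R)-5-[(2,2-dimethyl-1,3-dioxan-5-ylidene)methyl]-4-[(1S)-1-hydroxy-3-methylidenepent-4-en-1-yl]-3-methyloxolan-2-one | C=CC(=C)C[C@H](O)[C@@H]1[C@H](OC(=O)[C@H]1C)C=C2COC(C)(C)OC2 | intermediate
18 | methyl (2R)-3-hydroxy-2-methylpropanoate | COC(=O)[C@H](C)CO | starting material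
19 | methyl (2R)-3-[(tert-butyldiphenylsilyl)oxy]-2-methylpropanoate | COC(=O)[C@H](C)CO[Si](c1ccccc1)(c1ccccc1)C(C)(C)C | intermediate
20 | (2R)-3-[(tert-butyldiphenylsilyl)oxy]-2-methylpropanoic acid | OC(=O)[C@H](C)CO[Si](c1ccccc1)(c1ccccc1)C(C)(C)C | intermediate
21 | ester of 17 (C8–O) with 20; diene and acetonide intact | C=CC(=C)C[C@H](OC(=O)[C@H](C)CO[Si](c1ccccc1)(c1ccccc1)C(C)(C)C)[C@@H]2[C@H](OC(=O)[C@H]2C)C=C3COC(C)(C)OC3 | intermediate
22 | (E)-allyl pinacol boronate from 21 (H at C14, Bpin at C2) | C/C(=C\CB1OC(C)(C)C(C)(C)O1)C[C@H](OC(=O)[C@H](C)CO[Si](c2ccccc2)(c2ccccc2)C(C)(C)C)[C@@H]3[C@H](OC(=O)[C@H]3C)C=C4COC(C)(C)OC4 | intermediate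
23 | diol from 22 (C3–OH and C15–OH free) | C/C(=C\CB1OC(C)(C)C(C)(C)O1)C[C@H](OC(=O)[C@H](C)CO[Si](c2ccccc2)(c2ccccc2)C(C)(C)C)[C@@H]3[C@H](OC(=O)[C@H]3C)C=C(CO)CO | intermediate
24 | mono(imidazole-1-carboxylate) of diol 23 | C/C(=C\CB1OC(C)(C)C(C)(C)O1)C[C@H](OC(=O)[C@H](C)CO[Si](c2ccccc2)(c2ccccc2)C(C)(C)C)[C@@H]3[C@H](OC(=O)[C@H]3C)C=C(CO)COC(=O)n4ccnc4 | intermediate (not isolated)
25 | cyclic carbonate of 23 (5-ylidene-1,3-dioxan-2-one) | C/C(=C\CB1OC(C)(C)C(C)(C)O1)C[C@H](OC(=O)[C@H](C)CO[Si](c2ccccc2)(c2ccccc2)C(C)(C)C)[C@@H]3[C@H](OC(=O)[C@H]3C)C=C4COC(=O)OC4 | intermediate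
26 | 15-O-(pinacolboryl) ether of 27 | C=C[C@]1(C)C[C@H](OC(=O)[C@H](C)CO[Si](c2ccccc2)(c2ccccc2)C(C)(C)C)[C@@H]3[C@H](OC(=O)[C@H]3C)[C@H]1C(=C)COB4OC(C)(C)C(C)(C)O4 | intermediate (not isolated)
27 | (3S,3aR,4S,6S,7R,7aR)-6-ethenyl-7-(3-hydroxyprop-1-en-2-yl)-3,6-dimethyl-2-oxooctahydro-1-benzofuran-4-yl (2R)-3-[(tert-butyldiphenylsilyl)oxy]-2-methylpropanoate | C=C[C@]1(C)C[C@H](OC(=O)[C@H](C)CO[Si](c2ccccc2)(c2ccccc2)C(C)(C)C)[C@@H]3[C@H](OC(=O)[C@H]3C)[C@H]1C(=C)CO | intermediate
28 | (3S,3aR,4S,6S,7R,7aR)-6-ethenyl-7-(3-hydroxyprop-1-en-2-yl)-3,6-dimethyl-2-oxooctahydro-1-benzofuran-4-yl (2R)-3-hydroxy-2-methylpropanoate | C=C[C@]1(C)C[C@H](OC(=O)[C@H](C)CO)[C@@H]2[C@H](OC(=O)[C@H]2C)[C@H]1C(=C)CO | target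

**Count and risks**

Total steps: 16. Longest linear sequence: 13 steps (1, 2, 4–8, 11–16, from 1).

Steps most likely to fail:

1. Step 15 (Proposed new method). What may go wrong: reductive elimination in the 1,1′ mode towards the ten-membered ring, protodeboronation before transmetalation, ionisation of the allylic lactone C6–O bond, or oligomerisation of the alkylidene carbonate. The fallback uses known chemistry: the neutral Pd-catalysed coupling of allylic carbonates with allyl stannanes, whose tethered allyl stannane/allyl carboxylate variant is an established closure of 1,2-dialkenylcycloalkanes. It sets out from 22. Perborate oxidation of the C–B bond would give the (E)-allylic alcohol F1, Appel chlorination (PPh3, CCl4) the allylic chloride F2, and SN2 displacement with Bu3SnLi at −78 °C the allyl stannane F3. Methanolysis of the acetonide (PPTS, MeOH) would give the stannyl diol F4, and CDI, through the stannyl mono-imidazolide F5, the stannyl cyclic carbonate F6. Pd(PPh3)4 in THF at 50 °C should then close the ring to the tin alkoxide F7, whose hydrolysis on work-up comes back to the route at 27.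

2. Step 8. What may go wrong: poor or reversed facial selectivity in the addition to the C8 aldehyde, and translactonisation of the new γ-hydroxy lactone towards the 8,12-olide if the work-up turns basic. The fallback sets out from 15. The Barbier addition is run as before, and the C8-epimeric alcohol F8 is not discarded but esterified with acid 20 under Mitsunobu conditions (PPh3, DIAD, THF, 0 °C). This inverts C8 and comes back to the route at 21, so the stereocentre is corrected in the C–O bond formation instead of the C–C bond formation.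

3. Step 13. What may go wrong: protodeboronation of the allyl boronate, or exchange of pinacol for the liberated 1,3-diol, during the acidic methanolysis. The fallback sets out from 21 and reverses the order of events so that boron never meets acid or a free diol. Methanolysis of the acetonide would give the diene diol F9, and CDI, through the diene mono-imidazolide F10, the diene cyclic carbonate F11. The iron-catalysed 1,4-hydroboration is then carried out last and comes back to the route at 25; the price is that the low-valent iron catalyst must tolerate the allylic carbonate.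

Further compounds
F1 | step 15 | (E)-allylic alcohol: 22 with C2–OH in place of C2–Bpin | C/C(=C\CO)C[C@H](OC(=O)[C@H](C)CO[Si](c1ccccc1)(c1ccccc1)C(C)(C)C)[C@@H]2[C@H](OC(=O)[C@H]2C)C=C3COC(C)(C)OC3
F2 | step 15 | (E)-allylic chloride from F1 | C/C(=C\CCl)C[C@H](OC(=O)[C@H](C)CO[Si](c1ccccc1)(c1ccccc1)C(C)(C)C)[C@@H]2[C@H](OC(=O)[C@H]2C)C=C3COC(C)(C)OC3
F3 | step 15 | (E)-allyl tributylstannane (acetonide) | C/C(=C\C[Sn](CCCC)(CCCC)CCCC)C[C@H](OC(=O)[C@H](C)CO[Si](c1ccccc1)(c1ccccc1)C(C)(C)C)[C@@H]2[C@H](OC(=O)[C@H]2C)C=C3COC(C)(C)OC3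
F4 | step 15 | stannyl diol from F3 | C/C(=C\C[Sn](CCCC)(CCCC)CCCC)C[C@H](OC(=O)[C@H](C)CO[Si](c1ccccc1)(c1ccccc1)C(C)(C)C)[C@@H]2[C@H](OC(=O)[C@H]2C)C=C(CO)CO
F5 | step 15 | stannyl mono(imidazole-1-carboxylate) of F4 | C/C(=C\C[Sn](CCCC)(CCCC)CCCC)C[C@H](OC(=O)[C@H](C)CO[Si](c1ccccc1)(c1ccccc1)C(C)(C)C)[C@@H]2[C@H](OC(=O)[C@H]2C)C=C(CO)COC(=O)n3ccnc3
F6 | step 15 | stannyl cyclic carbonate (tin analogue of 25) | C/C(=C\C[Sn](CCCC)(CCCC)CCCC)C[C@H](OC(=O)[C@H](C)CO[Si](c1ccccc1)(c1ccccc1)C(C)(C)C)[C@@H]2[C@H](OC(=O)[C@H]2C)C=C3COC(=O)OC3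
F7 | step 15 | 15-O-(tributylstannyl) ether of 27 | C=C[C@]1(C)C[C@H](OC(=O)[C@H](C)CO[Si](c2ccccc2)(c2ccccc2)C(C)(C)C)[C@@H]3[C@H](OC(=O)[C@H]3C)[C@H]1C(=C)CO[Sn](CCCC)(CCCC)CCCC
F8 | step 8 | C8 epimer of 17 ((1R)-1-hydroxy-3-methylidenepent-4-en-1-yl side chain) | C=CC(=C)C[C@@H](O)[C@@H]1[C@H](OC(=O)[C@H]1C)C=C2COC(C)(C)OC2
F9 | step 13 | diene diol: 21 with the acetonide removed | C=CC(=C)C[C@H](OC(=O)[C@H](C)CO[Si](c1ccccc1)(c1ccccc1)C(C)(C)C)[C@@H]2[C@H](OC(=O)[C@H]2C)C=C(CO)CO
F10 | step 13 | diene mono(imidazole-1-carboxylate) of F9 | C=CC(=C)C[C@H](OC(=O)[C@H](C)CO[Si](c1ccccc1)(c1ccccc1)C(C)(C)C)[C@@H]2[C@H](OC(=O)[C@H]2C)C=C(CO)COC(=O)n3ccnc3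
F11 | step 13 | diene cyclic carbonate (5-ylidene-1,3-dioxan-2-one) | C=CC(=C)C[C@H](OC(=O)[C@H](C)CO[Si](c1ccccc1)(c1ccccc1)C(C)(C)C)[C@@H]2[C@H](OC(=O)[C@H]2C)C=C3COC(=O)OC3
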